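**Plan** (numbering: decalin C1–C10; chain C11, C12, C13 (bears CH2OH), C14, C15, C16; butenolide C17 (β-carbon), C18, C19 (C=O), C20 (OCH2))

Cuts, in retro order: the C13 CH2OH goes back to a carboxyl; C17=C18 (intramolecular Horner–Wadsworth–Emmons, HWE, on a C17 ketone); C13=C14 (a C13 rhodium carbenoid opens a furan); C12–C13 (acetoacetate alkylation); the C8=C9 alkene goes back to the lactone of (+)-sclareolide.
Enabling feature: C14–C15=C16–C17–C20, with C15=C16 cis and oxygen on C17 and C20, is furfuryl alcohol written open (furan C5, C4=C3, C2 and its CH2O). C13 carries C12 and a carboxyl, so it can be a diazoester carbon whose carbene opens the furan ring to the Z,E-diene and the C17 ketone at once.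
Forward order: rings A and B come intact from sclareolide; the chain is joined at C12–C13 and then at C13=C14 (furan ring opened); the butenolide ring closes last at C17=C18; the C13 carboxyl is reduced at the end.
Stereochemistry: C5 and C10 (both S) are carried from (+)-sclareolide and C8/C9 are erased on purpose; C15=C16 Z is the former ring bond of the furan; C13=C14 E is set in the ring opening.

Key step: step 8

Notation: Dr = (4aS,8aS)-2,5,5,8a-tetramethyl-3,4,4a,5,6,7,8,8a-octahydronaphthalen-1-yl (the drimane bicycle with the C8=C9 alkene, attached through C9).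
Assumption: as with simple diazoacetates, the carbenoid opening of a 2-substituted furan is taken to deliver the ring-derived alkene cis and the new alkene with the ester trans to the chain.

Step 1
Reactants: 1 (+)-sclareolide
Product: 3 methyl homodrim-8-en-12-oate (Dr–CH2–CO2Me), via homodrim-8-en-12-oic acid 2 (not isolated)
Conditions: conc. H2SO4 (cat.), MeOH, rt to 40 °C
Reagents that add atoms: methanol, CO
Why: Acid ionises the tertiary C8–O bond of the lactone (E1), the C8 cation should settle mainly on the tetrasubstituted C8=C9 alkene under these equilibrating conditions, and the freed acid undergoes Fischer esterification; C5 and C10 are untouched, and minor C7=C8 and exocyclic isomers are to be removed on AgNO3-impregnated silica here or after step 2.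

Step 2
Reactants: 3 methyl homodrim-8-en-12-oate
Product: 4 homodrim-8-en-12-ol (Dr–CH2CH2OH)
Conditions: LiAlH4, THF, 0 °C to rt
Reagents that add atoms: none
Why: LiAlH4 reduction of an unhindered methyl ester to the primary alcohol is routine and leaves the tetrasubstituted alkene alone.

Step 3
Reactants: 4 homodrim-8-en-12-ol
Product: 5 homodrim-8-en-12-yl iodide (Dr–CH2CH2I)
Conditions: PPh3, I2, imidazole, CH2Cl2, 0 °C to rt, dark
Reagents that add atoms: iodine, [I][I]
Why: In the Appel iodination iodide displaces the alkoxyphosphonium group at the primary C12 by SN2, and the hindered alkene is a spectator, as with homoallylic terpenoid alcohols in general.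

Step 4
Reactants: 6 2,2,6-trimethyl-4H-1,3-dioxin-4-one
Product: 8 2-(trimethylsilyl)ethyl acetoacetate, via acetylketene 7 (not isolated)
Conditions: 2-(trimethylsilyl)ethanol, toluene, 110 °C, acetone distilled off
Reagents that add atoms: 2-(trimethylsilyl)ethanol, C[Si](C)(C)CCO
Why: Thermal retro-hetero-Diels–Alder loss of acetone gives acetylketene, which the alcohol traps as the β-keto ester (standard acetoacetylation).

Step 5
Reactants: 5 homodrim-8-en-12-yl iodide; 8 2-(trimethylsilyl)ethyl acetoacetate
Product: 9 2-(trimethylsilyl)ethyl 2-acetyl-4-(Dr)butanoate (both C13 epimers)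
Conditions: NaH, THF–DMF, 0 °C; then 5, 55 °C (8 in excess)
Reagents that add atoms: none
Why: Acetoacetic ester alkylation forms C12–C13 by SN2 at the primary iodide; the soft stabilised enolate should favour substitution over E2, the excess of 8 limits dialkylation, and the C13 centre does not matter because the next step erases it.

Step 6
Reactants: 9 2-(trimethylsilyl)ethyl 2-acetyl-4-(Dr)butanoate
Product: 10 2-(trimethylsilyl)ethyl 2-diazo-4-(Dr)butanoate
Conditions: p-ABSA, DBU, MeCN, 0 °C to rt
Reagents that add atoms: 4-acetamidobenzenesulfonyl azide (p-ABSA), CC(=O)Nc1ccc(cc1)S(=O)(=O)N=[N+]=[N-]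
Why: Deacylative (Regitz-type) diazo transfer, in which the enolate adds to the sulfonyl azide and the adduct loses the acetyl group to the sulfonamide nitrogen, is the standard entry to α-alkyl-α-diazoesters from α-alkyl acetoacetates.

Step 7
Reactants: 11 furfuryl alcohol; 12 diethylphosphonoacetic acid
Product: 13 furan-2-ylmethyl 2-(diethoxyphosphoryl)acetate
Conditions: DCC, DMAP (cat.), CH2Cl2, 0 °C to rt
Reagents that add atoms: none
Why: Steglich esterification runs under neutral conditions, so the acid-sensitive furfuryl alcohol is acylated without polymerisation.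

Step 8
Reactants: 10 2-(trimethylsilyl)ethyl 2-diazo-4-(Dr)butanoate; 13 furan-2-ylmethyl 2-(diethoxyphosphoryl)acetate
Product: 14 2-(trimethylsilyl)ethyl (2E,4Z)-7-{[2-(diethoxyphosphoryl)acetyl]oxy}-6-oxo-2-[2-(Dr)ethyl]hepta-2,4-dienoate
Conditions: Rh2(O2CCPh3)4 (1 mol %), 13 (4 equiv), CH2Cl2, −78 °C, slow addition of 10; then to rt
Reagents that add atoms: none
Why: Proposed new method: Rh2(O2CCPh3)4, a carboxylate dimer of divalent rhodium, should expel N2 from 10 at −78 °C, and the electrophilic carbenoid carbon C13 should be captured by the unsubstituted α-carbon of the furan in 13 (the later C14), giving a cyclopropane or the equivalent oxocarbenium/rhodium-enolate zwitterion that collapses by making C13=C14 and breaking the ring C–O bond, which frees the C17 ketone. The closest known reaction types are the rhodium-carbenoid ring opening of 2-substituted furans by diazoacetates and diazoketones to cis,trans-6-oxo-2,4-dienoates, and the intermolecular cyclopropanation, cyclopropenation and indole alkylation of α-alkyl-α-diazoesters with this bulky carboxylate catalyst at low temperature; their combination on one substrate is the untested part. The step closes no ring and creates no stereocentre: it opens the furan ring and sets two alkene geometries. C15=C16 stays Z because it is the C3=C4 bond of the furan and lies in a ring until the C–O bond breaks, and C13=C14 should form E (ester trans to C15) as the less hindered tiglate-type arrangement, any 13Z material being correctable through reversible oxa-6π closure to the 2H-pyran, which scrambles C13=C14 only. Three selectivities are needed: attack at furan C5 and not C2 (C2 carries the acyloxymethyl group), capture ahead of 1,2-hydride shift from C12 (bulky triphenylacetate ligands, −78 °C, slow addition of 10 to excess 13), and no intramolecular escape (C8 and C10, the carbons a five-membered C–H insertion would need, bear no hydrogen, and addition to C8=C9 would give a strained bicyclo[2.1.0]pentane).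

Step 9
Reactants: 14 the (2E,4Z)-6-oxo dienoate carrying the phosphonoacetate
Product: 15 2-(trimethylsilyl)ethyl (2E,4Z)-5-(5-oxo-2,5-dihydrofuran-3-yl)-2-[2-(Dr)ethyl]penta-2,4-dienoate
Conditions: LiCl, i-Pr2NEt, MeCN, 0 °C to rt
Reagents that add atoms: none
Why: Intramolecular HWE reaction under mild LiCl/amine conditions, in which the lithium-chelated phosphonate carbanion adds 5-exo-trig to the C17 ketone and diethyl phosphate is eliminated to form C17=C18, is an established butenolide synthesis from α-acyloxy ketones; the weak base should leave the cis C15=C16 bond and the silylethyl ester intact, and it drains any ketone/2H-pyran equilibrium irreversibly.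

Step 10
Reactants: 15 butenolide trienoate
Product: 16 (2E,4Z)-5-(5-oxo-2,5-dihydrofuran-3-yl)-2-[2-(Dr)ethyl]penta-2,4-dienoic acid
Conditions: TBAF, AcOH (1:1), THF, 0 °C to rt
Reagents that add atoms: none
Why: Fluoride attack at silicon triggers β-fragmentation of the 2-(trimethylsilyl)ethyl ester to the carboxylate, and the acetic acid buffer keeps the medium non-basic so that the acidic C20 methylene of the butenolide and the cis alkene should not isomerise.

Step 11
Reactants: 16 the C13 carboxylic acid
Product: 18 target CNP0232848.4, via isobutyl carbonic mixed anhydride 17 (not isolated)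
Conditions: i-BuOCOCl, N-methylmorpholine, THF, −15 °C; then NaBH4, THF–H2O, −15 to 0 °C
Reagents that add atoms: none
Why: Mixed carbonic anhydride activation followed by cold NaBH4 is the standard chemoselective reduction of a carboxylic acid beside esters and lactones, since hydride attacks the far more electrophilic anhydride acyl carbon (1,2-addition, then reduction of the aldehyde) while the butenolide and the alkenes should survive the short cold exposure.

**Compound list**

1 | (+)-sclareolide, (3aR,5aS,9aS,9bR)-3a,6,6,9a-tetramethyldecahydronaphtho[2,1-b]furan-2(1H)-one | C[C@]12CCCC([C@@H]1CC[C@@]3([C@@H]2CC(=O)O3)C)(C)C | starting material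
2 | homodrim-8-en-12-oic acid, 2-(Dr)acetic acid | CC1=C(CC(=O)O)[C@@]2(C)CCCC(C)(C)[C@@H]2CC1 | intermediate (not isolated)
3 | methyl homodrim-8-en-12-oate, methyl 2-(Dr)acetate | CC1=C(CC(=O)OC)[C@@]2(C)CCCC(C)(C)[C@@H]2CC1 | intermediate
4 | homodrim-8-en-12-ol, 2-(Dr)ethanol | CC1=C(CCO)[C@@]2(C)CCCC(C)(C)[C@@H]2CC1 | intermediate
5 | homodrim-8-en-12-yl iodide, (4aS,8aS)-1-(2-iodoethyl)-2,5,5,8a-tetramethyl-3,4,4a,5,6,7,8,8a-octahydronaphthalene | CC1=C(CCI)[C@@]2(C)CCCC(C)(C)[C@@H]2CC1 | intermediate
6 | 2,2,6-trimethyl-4H-1,3-dioxin-4-one | CC1=CC(=O)OC(C)(C)O1 | starting material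
7 | acetylketene (3-oxobut-1-en-1-one) | CC(=O)C=C=O | intermediate (not isolated)
8 | 2-(trimethylsilyl)ethyl 3-oxobutanoate | CC(=O)CC(=O)OCC[Si](C)(C)C | intermediate
9 | 2-(trimethylsilyl)ethyl 2-acetyl-4-(Dr)butanoate, both C13 epimers | CC1=C(CCC(C(C)=O)C(=O)OCC[Si](C)(C)C)[C@@]2(C)CCCC(C)(C)[C@@H]2CC1 | intermediate
10 | 2-(trimethylsilyl)ethyl 2-diazo-4-(Dr)butanoate | CC1=C(CCC(=[N+]=[N-])C(=O)OCC[Si](C)(C)C)[C@@]2(C)CCCC(C)(C)[C@@H]2CC1 | intermediate
11 | furfuryl alcohol (furan-2-ylmethanol) | OCc1ccco1 | starting material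
12 | diethylphosphonoacetic acid, 2-(diethoxyphosphoryl)acetic acid | OC(=O)CP(=O)(OCC)OCC | starting material
13 | furan-2-ylmethyl 2-(diethoxyphosphoryl)acetate | O=C(CP(=O)(OCC)OCC)OCc1ccco1 | intermediate
14 | 2-(trimethylsilyl)ethyl (2E,4Z)-7-{[2-(diethoxyphosphoryl)acetyl]oxy}-6-oxo-2-[2-(Dr)ethyl]hepta-2,4-dienoate (13E,15Z in target numbering) | CC1=C(CC/C(=C\C=C/C(=O)COC(=O)CP(=O)(OCC)OCC)C(=O)OCC[Si](C)(C)C)[C@@]2(C)CCCC(C)(C)[C@@H]2CC1 | intermediate
15 | 2-(trimethylsilyl)ethyl (2E,4Z)-5-(5-oxo-2,5-dihydrofuran-3-yl)-2-[2-(Dr)ethyl]penta-2,4-dienoate | CC1=C(CC/C(=C\C=C/C2=CC(=O)OC2)C(=O)OCC[Si](C)(C)C)[C@@]2(C)CCCC(C)(C)[C@@H]2CC1 | intermediate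
16 | (2E,4Z)-5-(5-oxo-2,5-dihydrofuran-3-yl)-2-[2-(Dr)ethyl]penta-2,4-dienoic acid | CC1=C(CC/C(=C\C=C/C2=CC(=O)OC2)C(=O)O)[C@@]2(C)CCCC(C)(C)[C@@H]2CC1 | intermediate
17 | isobutyl carbonic mixed anhydride of 16 | CC1=C(CC/C(=C\C=C/C2=CC(=O)OC2)C(=O)OC(=O)OCC(C)C)[C@@]2(C)CCCC(C)(C)[C@@H]2CC1 | intermediate (not isolated)
18 | CNP0232848.4, 4-[(1Z,3E)-4-(hydroxymethyl)-6-(Dr)hexa-1,3-dien-1-yl]furan-2(5H)-one | CC1=C(CC/C(=C\C=C/C2=CC(=O)OC2)CO)[C@@]2(C)CCCC(C)(C)[C@@H]2CC1 | target

**Totals**

Total step count: 11. Longest linear sequence: 9 steps from (+)-sclareolide (steps 1, 2, 3, 5, 6, 8, 9, 10, 11); steps 4 and 7 are one-step side branches.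

**Steps most likely to fail**

1. Step 8 (bears the label). Hydride migration from C12 to the carbenoid carbon may outrun capture by the furan, or the ring opening may deliver C13=C14 with the wrong geometry without equilibrating. The fallback uses known reactions only, sets out from iodide 5 and acid 12, and comes back at 15. Acid 12 is esterified with 2-(trimethylsilyl)ethanol (DCC, DMAP, CH2Cl2) to 2-(trimethylsilyl)ethyl 2-(diethoxyphosphoryl)acetate F1. Its sodium salt (NaH, DMF, 60 °C) is alkylated by 5 to 2-(trimethylsilyl)ethyl 2-(diethoxyphosphoryl)-4-(Dr)butanoate F2. HWE olefination of F2 with the known (Z)-3-iodoacrolein (LiCl, DBU, MeCN) should give 2-(trimethylsilyl)ethyl (2E,4Z)-5-iodo-2-[2-(Dr)ethyl]penta-2,4-dienoate F3, because α-alkyl phosphonoacetates give the tiglate-type E-enoate and the cis iodoalkene is carried from the aldehyde. Stille coupling of F3 with the known 4-(tributylstannyl)furan-2(5H)-one (Pd2(dba)3 as the zerovalent palladium source, AsPh3, DMF, rt) proceeds with retention at the cis iodoalkene and gives 15; steps 10 and 11 then follow unchanged.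

2. Step 1. Proton loss from the C8 cation may not be regioselective enough, and separating the C7=C8 and exocyclic isomers may be impractical. The fallback fixes the alkene position by conjugation; it sets out from 1 and comes back at 4. The lactone enolate (KN(SiMe3)2, THF, −78 °C) is hydroxylated with the Davis oxaziridine to 11-hydroxysclareolide F4 (C11 configuration immaterial). LiAlH4 opens it to the 8α,11,12-triol F5, and NaIO4 (THF–H2O) cleaves the 11,12-glycol to 8α-hydroxydriman-11-al F6. Acid-catalysed dehydration (p-TsOH, benzene, reflux) can end only at drim-8-en-11-al F7, a β-cyclocitral-type enal in which conjugation holds the alkene at C8=C9. Wittig methylenation (Ph3P=CH2, THF) gives the vinyl diene F8, and 9-BBN followed by H2O2/NaOH hydroborates only the terminal vinyl group to give 4.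

3. Step 11. Hydride may be delivered in a conjugate sense into the trienyl anhydride, or may attack the lactone carbonyl. The fallback separates activation from hydride delivery; it sets out from 16 and comes back at 18. Acid 16 is converted (EtSH, DCC, DMAP, CH2Cl2, 0 °C) into the S-ethyl thioester F9. Fukuyama reduction (Et3SiH, Pd on carbon, acetone, rt) stops at the trienal F10. Luche reduction (NaBH4, CeCl3·7H2O, MeOH, −78 °C) is 1,2-selective for the aldehyde, spares the butenolide and gives 18.

**Further compounds**

F1 | step 8 | 2-(trimethylsilyl)ethyl 2-(diethoxyphosphoryl)acetate | CCOP(=O)(OCC)CC(=O)OCC[Si](C)(C)C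
F2 | step 8 | 2-(trimethylsilyl)ethyl 2-(diethoxyphosphoryl)-4-(Dr)butanoate, both C13 epimers | CC1=C(CCC(C(=O)OCC[Si](C)(C)C)P(=O)(OCC)OCC)[C@@]2(C)CCCC(C)(C)[C@@H]2CC1
F3 | step 8 | 2-(trimethylsilyl)ethyl (2E,4Z)-5-iodo-2-[2-(Dr)ethyl]penta-2,4-dienoate | CC1=C(CC/C(=C\C=C/I)C(=O)OCC[Si](C)(C)C)[C@@]2(C)CCCC(C)(C)[C@@H]2CC1
F4 | step 1 | 11-hydroxysclareolide (α-hydroxy lactone, C11 epimer not defined) | C[C@]12CCCC([C@@H]1CC[C@@]3([C@@H]2C(O)C(=O)O3)C)(C)C
F5 | step 1 | 8α,11,12-triol from reduction of F4 | C[C@]12CCCC([C@@H]1CC[C@@](O)([C@@H]2C(O)CO)C)(C)C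
F6 | step 1 | 8α-hydroxydriman-11-al | C[C@]12CCCC([C@@H]1CC[C@@](O)([C@@H]2C=O)C)(C)C
F7 | step 1 | drim-8-en-11-al, (4aS,8aS)-2,5,5,8a-tetramethyl-3,4,4a,5,6,7,8,8a-octahydronaphthalene-1-carbaldehyde | CC1=C(C=O)[C@@]2(C)CCCC(C)(C)[C@@H]2CC1
F8 | step 1 | (4aS,8aS)-1-ethenyl-2,5,5,8a-tetramethyl-3,4,4a,5,6,7,8,8a-octahydronaphthalene | CC1=C(C=C)[C@@]2(C)CCCC(C)(C)[C@@H]2CC1
F9 | step 11 | S-ethyl (2E,4Z)-5-(5-oxo-2,5-dihydrofuran-3-yl)-2-[2-(Dr)ethyl]penta-2,4-dienethioate | CC1=C(CC/C(=C\C=C/C2=CC(=O)OC2)C(=O)SCC)[C@@]2(C)CCCC(C)(C)[C@@H]2CC1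
F10 | step 11 | (2E,4Z)-5-(5-oxo-2,5-dihydrofuran-3-yl)-2-[2-(Dr)ethyl]penta-2,4-dienal | CC1=C(CC/C(=C\C=C/C2=CC(=O)OC2)C=O)[C@@]2(C)CCCC(C)(C)[C@@H]2CC1
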